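## The problem

The target is a (2S)-flavanone. Ring C, a 2,3-dihydro-4H-pyran-4-one, is fused through C4a and C8a to a 5,7-dihydroxylated ring A and carries at C2 a 1,3,4,5-tetrasubstituted ring B. In ring B the methoxy group is flanked by a prenyl group and an (E)-3-hydroxy-3-methylbut-1-enyl group. C2 is the only stereocentre, so nothing in the molecule can relay to it and it has to be set by a catalyst. After that it must be kept away from the one process that erases it: a C3 enolate expels O1, or benzylic C2 ionises, ring C opens to a chalcone, and the chalcone recloses without control. The tertiary allylic alcohol is conjugated to the styrene and ionises with acid to a diene. The prenyl group does not tolerate strong acid, electrophiles, hydrogenation or carbenes. The usual ways of freeing protected phenols (acid for acetals, hydrogenolysis, Lewis acids for methyl ethers) each collide with one of these groups or with the ring B methyl ether. The two ortho positions of ring B are equivalent, so a 3-bromo-5-iodo arene can take the two side chains in either order. The feature that opens the key step is the oxygen pattern of ring A: C5, C7 and C8a carry oxygen, and C4a=C8a is at the same time the double bond of the ring C vinylogous ester (C4=O, C4a=C8a–O1). C5 to C8 can therefore be carried as a β-keto ester chain on C8a of a 2-aryl-dihydropyranone, and a Claisen bond from C4a to C5 builds ring A last, aromatic and with both phenols free. Flavanone numbering is used for these atoms in all intermediates.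

## Retrosynthesis

**18 to 17.** The target 18 is cut at C4a–C5, which turns ring A into a methyl β-keto ester chain on the dihydropyranone 17. The neighbouring cuts are less attractive: C4–C4a needs a protected phloroglucinol and an acidic acylation, and O1–C2 or O1–C8a go through a chalcone or an inversion at C2. The chosen cut needs no phenol protection and only a base matched to the ester. The forward reaction must close C4a onto C5 faster than ring C can open.

**17 to 15.** The β-keto ester of 17 is traced to the dioxinone 15 by cutting the C5–OCH3 bond. The dioxinone is a masked acylketene, so the acidic, self-condensing keto ester appears only one step before it is used. The forward step is a neutral thermolysis in the presence of methanol through the acylketene 16.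

**15 to 13.** Ring C of 15 is opened at O1–C8a to the δ-hydroxy-β-diketone 14, carried as its bis-silyl ether 13. This cut keeps the C2–O bond, so the carbinol configuration of 13 becomes C2 of the target with retention. A hetero-Diels–Alder construction of ring C would need a diene that already carries the dioxinone chain. The forward step has to free the benzylic alcohol and dehydrate under acid mild enough for the tertiary allylic alcohol, before the open chain can aromatise.

**13 to 10 and 12.** The chain of 13 is cut at C4–C4a into the β-silyloxy N-methoxy-N-methylamide 10 and the dianion of the keto-dioxinone 12. A cut at C8a–C8 would need an enolisable β-keto acyl donor, which the dianion would simply deprotonate. Fragment 12 comes in one step from the commercial dioxinone 11 by acylation at the methyl group.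

**10 to 6 and 7.** In 10 both hydroxyl groups carry triethylsilyl groups, put on together from the diol 9. The prenyl group of 9 is cut at the aryl–CH2 bond (Stille coupling of the bromide 8). The hydroxybutenyl group of 8 is cut at the aryl–CH= bond (Heck reaction of the iodide 6 with 2-methylbut-3-en-2-ol 7). Iodine is used first because it reacts under conditions that leave bromine alone. Doing the couplings after the aldol keeps the Lewis-acid catalyst away from a free tertiary alcohol and allows a single silylation for both hydroxyl groups.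

**6 to 1.** Amide 6 comes from the ester 5, and 5 from the aldehyde 3 by cutting C2–C3 (enantioselective acetate aldol). The stereocentre is thus set on a simple, electron-poor aldehyde with no sensitive group. Aldehyde 3 comes from commercial 3-bromo-4-hydroxybenzaldehyde 1 by ortho-iodination (2) and O-methylation.

## Roads not taken

**Alternative 1:** The cut is the C3=C4 bond, with C4 masked as a silyl enol ether. The diene A2 has a vinyl group on C2 and a 1-silyloxyvinyl group on ring A. The second-generation Grubbs catalyst would join them into the 4-silyloxy-2H-chromene A1, and enol ether hydrolysis and desilylation would follow. The closure is neutral, the masked ketone cannot form a C3 enolate during the closure, and ring-closing metathesis of silyl enol ethers is a known reaction class. For this target the weak point is chemoselectivity. A2 has four olefins, and the catalyst can engage the prenyl group (truncation by cross metathesis) or the styrene of ring B. The desired partner is a hindered, electron-rich 1,1-disubstituted olefin between two ortho oxygen substituents. The C2–O bond of A2 is allylic and benzylic, so ruthenium hydride isomerisation or ionisation threatens the stereocentre. Four silyl groups must also come off afterwards. This road has the better-precedented ring closure and avoids base on the finished flavanone. The chosen plan sets against it that no step after the completion of ring B touches an olefin, and that ring A needs no protecting group.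

**Alternative 2:** The cut is C4–C4a. The β-aryloxy acid A4, activated with (CF3CO)2O in the presence of a hindered pyridine, would acylate the symmetric ring A to the chromanone A3. Ring A is symmetric, so there is no regiochemistry, and this Friedel–Crafts closure is the most reliable of the four ring closures considered. The weak points lie around it. Under acidic activation A4 can lose the phenol by elimination or ionise at C2, and the prenyl group meets an acid anhydride. The tertiary alcohol cannot be present, so an iodide is carried and a Heck reaction has to be run on the base-sensitive flavanone A3, followed by two desilylations. The stereocentre would come from a Mitsunobu etherification at a benzylic carbinol, which is prone to partial ionisation. The reliability of the key step is clearly better here. The chosen plan sets against it that its key step ends at the target with nothing to follow, and that neither side chain of ring B ever meets an acid.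

**Alternative 3:** The cut is C2–C3. The diazo ketone A6 would lose nitrogen on Rh2(PTTL)4, dirhodium tetrakis(N-phthaloyl-tert-leucinate), in the antipode chosen for the (S) product, and the carbene would insert into one enantiotopic benzylic C–H bond to give the flavanone A5. Ring C and the stereocentre would be made in one catalytic step from an achiral benzyl ether, which is more economical in stereochemical terms than any other plan here. The weak points are again the olefins. The prenyl group is an excellent carbene acceptor (cyclopropanation), and the ether oxygen can form an oxonium ylide that rearranges. Closure to a six-membered ring by insertion is less favoured than the usual five-membered mode, and enantiocontrol with a diazo ketone of this type is uncertain. Three desilylations follow. This road is shorter to the stereocentre. The chosen plan sets against it a stereocentre from a reliable aldol on a simple aldehyde and a key step whose reagent has no reason to attack the olefins.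

Key step: step 12

Assumption: the ketene silyl acetal of methyl acetate and tributyl(3-methylbut-2-enyl)stannane are taken as purchasable reagents, and the antipode of the aldol catalyst is defined by the required Si-face attack, to be confirmed on 5 (Mosher ester) before material is advanced.

## Route

Step 1
Reactants: 1 3-bromo-4-hydroxybenzaldehyde
Product: 2 3-bromo-4-hydroxy-5-iodobenzaldehyde
Conditions: NIS, AcOH, rt
Reagents that add atoms: N-iodosuccinimide, O=C1CCC(=O)N1I
Why: Electrophilic aromatic iodination; the phenol directs to its only free ortho position, since the para position carries the formyl group.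

Step 2
Reactants: 2 3-bromo-4-hydroxy-5-iodobenzaldehyde
Product: 3 3-bromo-5-iodo-4-methoxybenzaldehyde
Conditions: MeI, K2CO3, DMF, rt
Reagents that add atoms: iodomethane, CI
Why: Williamson ether synthesis; the phenol between two halogens is acidic and methylates cleanly on oxygen.

Step 3
Reactants: 3 3-bromo-5-iodo-4-methoxybenzaldehyde
Product: 5 methyl (S)-3-(3-bromo-5-iodo-4-methoxyphenyl)-3-hydroxypropanoate, via trimethylsilyl ether of the aldol adduct 4 (not isolated)
Conditions: 1-methoxy-1-(trimethylsilyloxy)ethene, Ti(OiPr)4 (2 mol%), Schiff-base ligand from 2-amino-2'-hydroxy-1,1'-binaphthyl and 3-bromo-5-tert-butylsalicylaldehyde (antipode for Si-face attack), 3,5-di-tert-butylsalicylic acid, Et2O, −10 °C; then 1 M HCl, THF, 0 °C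
Reagents that add atoms: 1-methoxy-1-(trimethylsilyloxy)ethene, C=C(OC)O[Si](C)(C)C
Why: Catalytic enantioselective Mukaiyama acetate aldol, a reaction that works well with aromatic aldehydes. The chiral titanium complex blocks the Re face, so the ketene acetal adds to the Si face and sets the (S)-carbinol that becomes C2; dilute acid cleaves the silyl ether 4.

Step 4
Reactants: 5 methyl (S)-3-(3-bromo-5-iodo-4-methoxyphenyl)-3-hydroxypropanoate
Product: 6 (S)-3-(3-bromo-5-iodo-4-methoxyphenyl)-3-hydroxy-N-methoxy-N-methylpropanamide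
Conditions: MeNHOMe·HCl, AlMe3, CH2Cl2, 0 °C to rt
Reagents that add atoms: N,O-dimethylhydroxylamine hydrochloride, CNOC.Cl
Why: Aluminium amide aminolysis of an ester to the Weinreb amide; it tolerates the free β-hydroxyl and, unlike a Grignard base, does not exchange with the aryl iodide.

Step 5
Reactants: 6 (S)-3-(3-bromo-5-iodo-4-methoxyphenyl)-3-hydroxy-N-methoxy-N-methylpropanamide; 7 2-methylbut-3-en-2-ol
Product: 8 (S)-3-{3-bromo-5-[(E)-3-hydroxy-3-methylbut-1-enyl]-4-methoxyphenyl}-3-hydroxy-N-methoxy-N-methylpropanamide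
Conditions: Pd(OAc)2 (5 mol%), Bu4NCl, NaHCO3, DMF, 50 °C
Reagents that add atoms: none
Why: Heck reaction under ligand-free phase-transfer conditions, where oxidative addition occurs at C–I and leaves C–Br. The aryl group adds to the terminal carbon, and since the carbinol carbon has no hydrogen, β-hydride elimination can only give the E-styrene.

Step 6
Reactants: 8 (S)-3-{3-bromo-5-[(E)-3-hydroxy-3-methylbut-1-enyl]-4-methoxyphenyl}-3-hydroxy-N-methoxy-N-methylpropanamide
Product: 9 (S)-3-hydroxy-3-{3-[(E)-3-hydroxy-3-methylbut-1-enyl]-4-methoxy-5-(3-methylbut-2-enyl)phenyl}-N-methoxy-N-methylpropanamide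
Conditions: tributyl(3-methylbut-2-enyl)stannane, Pd(PPh3)4 (5 mol%), DMF, 90 °C
Reagents that add atoms: tributyl(3-methylbut-2-enyl)stannane, CCCC[Sn](CCCC)(CCCC)CC=C(C)C
Why: Stille coupling of an aryl bromide with a prenylstannane; reductive elimination at the less substituted allyl terminus should give the linear prenyl arene, and the neutral conditions spare both hydroxyl groups and the amide.

Step 7
Reactants: 9 (S)-3-hydroxy-3-{3-[(E)-3-hydroxy-3-methylbut-1-enyl]-4-methoxy-5-(3-methylbut-2-enyl)phenyl}-N-methoxy-N-methylpropanamide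
Product: 10 (S)-N-methoxy-3-{4-methoxy-3-(3-methylbut-2-enyl)-5-[(E)-3-methyl-3-(triethylsilyloxy)but-1-enyl]phenyl}-N-methyl-3-(triethylsilyloxy)propanamide
Conditions: TESOTf, 2,6-lutidine, CH2Cl2, −78 to 0 °C
Reagents that add atoms: triethylsilyl trifluoromethanesulfonate, CC[Si](CC)(CC)OS(=O)(=O)C(F)(F)F
Why: Silylation with a silyl triflate and a hindered base covers the secondary and the tertiary alcohol in one operation; the base keeps the medium free of acid.

Step 8
Reactants: 11 2,2,6-trimethyl-4H-1,3-dioxin-4-one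
Product: 12 2,2-dimethyl-6-(2-oxopropyl)-4H-1,3-dioxin-4-one
Conditions: LiHMDS (2 equiv), THF, −78 °C; then AcCl
Reagents that add atoms: acetyl chloride, CC(Cl)=O
Why: Vinylogous Claisen acylation: the lithium dienolate of the dioxinone is acylated at the methyl carbon; the second equivalent of base takes up the more acidic product.

Step 9
Reactants: 10 (S)-N-methoxy-3-{4-methoxy-3-(3-methylbut-2-enyl)-5-[(E)-3-methyl-3-(triethylsilyloxy)but-1-enyl]phenyl}-N-methyl-3-(triethylsilyloxy)propanamide; 12 2,2-dimethyl-6-(2-oxopropyl)-4H-1,3-dioxin-4-one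
Product: 13 2,2-dimethyl-6-[(6S)-6-{4-methoxy-3-(3-methylbut-2-enyl)-5-[(E)-3-methyl-3-(triethylsilyloxy)but-1-enyl]phenyl}-2,4-dioxo-6-(triethylsilyloxy)hexyl]-4H-1,3-dioxin-4-one
Conditions: 12, LDA (2 equiv per 12), THF, −78 °C; then 10, −78 to −40 °C; aq. NH4Cl
Reagents that add atoms: none
Why: Claisen-type C-acylation of the keto-dioxinone dianion at its terminal carbon by a Weinreb amide, the standard entry to diketo-dioxinones; the chelated tetrahedral intermediate prevents a second addition. This forms the C4–C4a bond.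

Step 10
Reactants: 13 2,2-dimethyl-6-[(6S)-6-{4-methoxy-3-(3-methylbut-2-enyl)-5-[(E)-3-methyl-3-(triethylsilyloxy)but-1-enyl]phenyl}-2,4-dioxo-6-(triethylsilyloxy)hexyl]-4H-1,3-dioxin-4-one
Product: 15 6-{[(2S)-2-{3-[(E)-3-hydroxy-3-methylbut-1-enyl]-4-methoxy-5-(3-methylbut-2-enyl)phenyl}-4-oxo-3,4-dihydro-2H-pyran-6-yl]methyl}-2,2-dimethyl-4H-1,3-dioxin-4-one, via desilylated dihydroxy diketo-dioxinone 14 (not isolated)
Conditions: HF·pyridine, pyridine, THF, 0 °C to rt; then PPTS (cat.), 4 Å MS, CH2Cl2, rt
Reagents that add atoms: none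
Why: Fluoride desilylation followed by the cyclodehydration of a δ-hydroxy-β-diketone to a 2,3-dihydro-4H-pyran-4-one: the benzylic hydroxyl adds to the C8a carbonyl and water is lost towards C4a. The C2–O bond is not broken, so C2 keeps its (S) configuration, and the weak acid should spare the tertiary allylic alcohol.

Step 11
Reactants: 15 6-{[(2S)-2-{3-[(E)-3-hydroxy-3-methylbut-1-enyl]-4-methoxy-5-(3-methylbut-2-enyl)phenyl}-4-oxo-3,4-dihydro-2H-pyran-6-yl]methyl}-2,2-dimethyl-4H-1,3-dioxin-4-one
Product: 17 methyl 4-[(2S)-2-{3-[(E)-3-hydroxy-3-methylbut-1-enyl]-4-methoxy-5-(3-methylbut-2-enyl)phenyl}-4-oxo-3,4-dihydro-2H-pyran-6-yl]-3-oxobutanoate, via acylketene 16 (not isolated)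
Conditions: MeOH (excess), toluene, 110 °C, sealed tube
Reagents that add atoms: methanol, CO
Why: Thermal retro-[4+2] fragmentation of the dioxinone releases acetone and the acylketene 16, which the large excess of methanol traps as the methyl β-keto ester; the medium is neutral throughout.

Step 12
Reactants: 17 methyl 4-[(2S)-2-{3-[(E)-3-hydroxy-3-methylbut-1-enyl]-4-methoxy-5-(3-methylbut-2-enyl)phenyl}-4-oxo-3,4-dihydro-2H-pyran-6-yl]-3-oxobutanoate
Product: 18 (S)-5,7-dihydroxy-2-{3-[(E)-3-hydroxy-3-methylbut-1-enyl]-4-methoxy-5-(3-methylbut-2-enyl)phenyl}chroman-4-one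
Conditions: Mg(OMe)2, MeOH, rt to 40 °C, argon; then aq. NH4Cl, 0 °C
Reagents that add atoms: none
Why: Proposed new method: Mg(OMe)2 should first form the chelated magnesium enolate of the β-keto ester (C5 to C7) and then remove a C8 proton, giving a dienolate that runs from C8 through C8a and C4a to the C4 oxygen; its C4a terminus attacks the chelate-activated ester carbon C5, methoxide is lost, and enolisation at C5 and C7 gives the aromatic ring A as its magnesium phenoxide, which is the driving force. The closest known reaction type is the Claisen-type cyclisation of open-chain 3,5,7-triketo esters to acylphloroglucinols under magnesium alkoxides; here the 7-keto enol is tied up as the ring C ether, which has not been shown. Ring A closes in a 6-(enolexo)-exo-trig mode. No stereocentre is formed, and C2 is not part of the reacting array. The selectivity needed is Claisen closure (C4a to C5) against aldol closure (C6 to C4) and against opening of ring C: the aldol adduct would be a bridged 2-oxabicyclo[3.3.1]nonane with the C4a=C8a double bond at a bridgehead, so it can only revert, whereas the Claisen path ends in an aromatic sink. Opening of ring C needs the C3 enolate, and the C6 and C8 protons are far more acidic, so the substrate is already a dianion before C3 could be touched. Methoxide matches the methyl ester, so ester exchange is degenerate, and conjugate addition of methoxide at C8a, if it occurs, breaks O1–C8a and not O1–C2 and so cannot touch the stereocentre.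

## Compound list

1 | 3-bromo-4-hydroxybenzaldehyde | O=Cc1ccc(O)c(Br)c1 | starting material
2 | 3-bromo-4-hydroxy-5-iodobenzaldehyde | O=Cc1cc(Br)c(O)c(I)c1 | intermediate
3 | 3-bromo-5-iodo-4-methoxybenzaldehyde | COc1c(Br)cc(C=O)cc1I | intermediate
4 | methyl (S)-3-(3-bromo-5-iodo-4-methoxyphenyl)-3-(trimethylsilyloxy)propanoate | COC(=O)C[C@H](O[Si](C)(C)C)c1cc(Br)c(OC)c(I)c1 | intermediate
5 | methyl (S)-3-(3-bromo-5-iodo-4-methoxyphenyl)-3-hydroxypropanoate | COC(=O)C[C@H](O)c1cc(Br)c(OC)c(I)c1 | intermediate
6 | (S)-3-(3-bromo-5-iodo-4-methoxyphenyl)-3-hydroxy-N-methoxy-N-methylpropanamide | CON(C)C(=O)C[C@H](O)c1cc(Br)c(OC)c(I)c1 | intermediate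
7 | 2-methylbut-3-en-2-ol | C=CC(C)(C)O | starting material
8 | (S)-3-{3-bromo-5-[(E)-3-hydroxy-3-methylbut-1-enyl]-4-methoxyphenyl}-3-hydroxy-N-methoxy-N-methylpropanamide | CON(C)C(=O)C[C@H](O)c1cc(Br)c(OC)c(/C=C/C(C)(C)O)c1 | intermediate
9 | (S)-3-hydroxy-3-{3-[(E)-3-hydroxy-3-methylbut-1-enyl]-4-methoxy-5-(3-methylbut-2-enyl)phenyl}-N-methoxy-N-methylpropanamide | CON(C)C(=O)C[C@H](O)c1cc(CC=C(C)C)c(OC)c(/C=C/C(C)(C)O)c1 | intermediate
10 | (S)-N-methoxy-3-{4-methoxy-3-(3-methylbut-2-enyl)-5-[(E)-3-methyl-3-(triethylsilyloxy)but-1-enyl]phenyl}-N-methyl-3-(triethylsilyloxy)propanamide | CON(C)C(=O)C[C@H](O[Si](CC)(CC)CC)c1cc(CC=C(C)C)c(OC)c(/C=C/C(C)(C)O[Si](CC)(CC)CC)c1 | intermediate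
11 | 2,2,6-trimethyl-4H-1,3-dioxin-4-one | CC1=CC(=O)OC(C)(C)O1 | starting material
12 | 2,2-dimethyl-6-(2-oxopropyl)-4H-1,3-dioxin-4-one | CC(=O)CC1=CC(=O)OC(C)(C)O1 | intermediate
13 | 2,2-dimethyl-6-[(6S)-6-{4-methoxy-3-(3-methylbut-2-enyl)-5-[(E)-3-methyl-3-(triethylsilyloxy)but-1-enyl]phenyl}-2,4-dioxo-6-(triethylsilyloxy)hexyl]-4H-1,3-dioxin-4-one | CC1(C)OC(=O)C=C(CC(=O)CC(=O)C[C@H](O[Si](CC)(CC)CC)c2cc(CC=C(C)C)c(OC)c(/C=C/C(C)(C)O[Si](CC)(CC)CC)c2)O1 | intermediate
14 | 6-[(6S)-6-hydroxy-6-{3-[(E)-3-hydroxy-3-methylbut-1-enyl]-4-methoxy-5-(3-methylbut-2-enyl)phenyl}-2,4-dioxohexyl]-2,2-dimethyl-4H-1,3-dioxin-4-one | CC1(C)OC(=O)C=C(CC(=O)CC(=O)C[C@H](O)c2cc(CC=C(C)C)c(OC)c(/C=C/C(C)(C)O)c2)O1 | intermediate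
15 | 6-{[(2S)-2-{3-[(E)-3-hydroxy-3-methylbut-1-enyl]-4-methoxy-5-(3-methylbut-2-enyl)phenyl}-4-oxo-3,4-dihydro-2H-pyran-6-yl]methyl}-2,2-dimethyl-4H-1,3-dioxin-4-one | CC1(C)OC(=O)C=C(CC2=CC(=O)C[C@@H](c3cc(CC=C(C)C)c(OC)c(/C=C/C(C)(C)O)c3)O2)O1 | intermediate
16 | 5-[(2S)-2-{3-[(E)-3-hydroxy-3-methylbut-1-enyl]-4-methoxy-5-(3-methylbut-2-enyl)phenyl}-4-oxo-3,4-dihydro-2H-pyran-6-yl]penta-1-ene-1,3-dione (acylketene) | O=C=CC(=O)CC1=CC(=O)C[C@@H](c2cc(CC=C(C)C)c(OC)c(/C=C/C(C)(C)O)c2)O1 | intermediate
17 | methyl 4-[(2S)-2-{3-[(E)-3-hydroxy-3-methylbut-1-enyl]-4-methoxy-5-(3-methylbut-2-enyl)phenyl}-4-oxo-3,4-dihydro-2H-pyran-6-yl]-3-oxobutanoate | COC(=O)CC(=O)CC1=CC(=O)C[C@@H](c2cc(CC=C(C)C)c(OC)c(/C=C/C(C)(C)O)c2)O1 | intermediate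
18 | (S)-5,7-dihydroxy-2-{3-[(E)-3-hydroxy-3-methylbut-1-enyl]-4-methoxy-5-(3-methylbut-2-enyl)phenyl}chroman-4-one | COc1c(/C=C/C(C)(C)O)cc([C@@H]2CC(=O)c3c(O)cc(O)cc3O2)cc1CC=C(C)C | target

## Step count and uncertain steps

Total step count: 12. Longest linear sequence: 11 steps (steps 1 to 7 and 9 to 12); step 8 makes the side fragment 12.

**Step 12 (key step, proposed new method).** The most likely failure is loss of enantiomeric purity. If the product phenoxide stays in the basic medium, ring C can open reversibly by elimination of O1 from a C3 enolate and reclose without control. The second possibility is that the closure stalls at the stage of the unreactive bis-enolate, and forcing it favours the first problem.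

The fallback uses only known reactions: the open-chain Claisen cyclisation, followed by closure of ring C with inversion. It sets out from 9 and returns to the route at 18.
- The benzylic alcohol of 9 is oxidised with MnO2 in CH2Cl2 to 3-{3-[(E)-3-hydroxy-3-methylbut-1-enyl]-4-methoxy-5-(3-methylbut-2-enyl)phenyl}-N-methoxy-N-methyl-3-oxopropanamide F1.
- Asymmetric transfer hydrogenation with RuCl[(R,R)-TsDPEN](p-cymene) in HCO2H/Et3N should give the antipodal alcohol (R)-3-hydroxy-3-{3-[(E)-3-hydroxy-3-methylbut-1-enyl]-4-methoxy-5-(3-methylbut-2-enyl)phenyl}-N-methoxy-N-methylpropanamide F2.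
- Silylation as in step 7 gives (R)-N-methoxy-3-{4-methoxy-3-(3-methylbut-2-enyl)-5-[(E)-3-methyl-3-(triethylsilyloxy)but-1-enyl]phenyl}-N-methyl-3-(triethylsilyloxy)propanamide F3.
- Acylation of the dianion of 12 as in step 9 gives 2,2-dimethyl-6-[(6R)-6-{4-methoxy-3-(3-methylbut-2-enyl)-5-[(E)-3-methyl-3-(triethylsilyloxy)but-1-enyl]phenyl}-2,4-dioxo-6-(triethylsilyloxy)hexyl]-4H-1,3-dioxin-4-one F4.
- Thermolysis in toluene and methanol opens the dioxinone to methyl (9R)-9-{4-methoxy-3-(3-methylbut-2-enyl)-5-[(E)-3-methyl-3-(triethylsilyloxy)but-1-enyl]phenyl}-3,5,7-trioxo-9-(triethylsilyloxy)nonanoate F5, which is not stored.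
- F5 is treated at once with Mg(OMe)2 in methanol; the Claisen cyclisation of such open-chain triketo esters should give (R)-3-{4-methoxy-3-(3-methylbut-2-enyl)-5-[(E)-3-methyl-3-(triethylsilyloxy)but-1-enyl]phenyl}-3-(triethylsilyloxy)-1-(2,4,6-trihydroxyphenyl)propan-1-one F6.
- HF·pyridine frees (R)-3-hydroxy-3-{3-[(E)-3-hydroxy-3-methylbut-1-enyl]-4-methoxy-5-(3-methylbut-2-enyl)phenyl}-1-(2,4,6-trihydroxyphenyl)propan-1-one F7.
- A Mitsunobu cyclisation (PPh3, DIAD, THF, high dilution) lets one of the two equivalent ortho phenols displace the activated benzylic oxygen with inversion and gives 18.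

**Step 10.** Two things may go wrong. The pyridine buffer may start the base-promoted aldol aromatisation of the open diketo-dioxinone before ring C has formed. The acid needed for dehydration may ionise the tertiary allylic alcohol or eliminate the benzylic hydroxyl.

The fallback forms ring C on a chain that is too short to aromatise and adds the last two carbons afterwards. It sets out from 10 and returns at 17.
- The dianion of allyl acetoacetate (NaH, then n-BuLi, THF) is acylated by 10 to allyl (7S)-7-{4-methoxy-3-(3-methylbut-2-enyl)-5-[(E)-3-methyl-3-(triethylsilyloxy)but-1-enyl]phenyl}-3,5-dioxo-7-(triethylsilyloxy)heptanoate F8.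
- HF·pyridine and then PPTS give allyl 2-[(2S)-2-{3-[(E)-3-hydroxy-3-methylbut-1-enyl]-4-methoxy-5-(3-methylbut-2-enyl)phenyl}-4-oxo-3,4-dihydro-2H-pyran-6-yl]acetate F9.
- Pd(PPh3)4 and morpholine remove the allyl group to give 2-[(2S)-2-{3-[(E)-3-hydroxy-3-methylbut-1-enyl]-4-methoxy-5-(3-methylbut-2-enyl)phenyl}-4-oxo-3,4-dihydro-2H-pyran-6-yl]acetic acid F10.
- Carbonyldiimidazole converts the acid into (2S)-2-{3-[(E)-3-hydroxy-3-methylbut-1-enyl]-4-methoxy-5-(3-methylbut-2-enyl)phenyl}-6-[2-(imidazol-1-yl)-2-oxoethyl]-2,3-dihydro-4H-pyran-4-one F11, used without isolation.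
- Decarboxylative acylation of Mg(O2CCH2CO2Me)2 by F11 gives 17.

**Step 9.** The basic dianion may remove a proton next to the amide and expel the β-silyloxy group, or proton transfer from the product may stop the reaction early.

The fallback replaces the acyl substitution by an aldol addition and an oxidation. It sets out from 10 and returns at 13.
- DIBAL-H in THF at −78 °C reduces the amide to (S)-3-{4-methoxy-3-(3-methylbut-2-enyl)-5-[(E)-3-methyl-3-(triethylsilyloxy)but-1-enyl]phenyl}-3-(triethylsilyloxy)propanal F12.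
- The dianion of 12 adds to the aldehyde at −78 °C, faster than any elimination, and gives 6-[(6S)-4-hydroxy-6-{4-methoxy-3-(3-methylbut-2-enyl)-5-[(E)-3-methyl-3-(triethylsilyloxy)but-1-enyl]phenyl}-2-oxo-6-(triethylsilyloxy)hexyl]-2,2-dimethyl-4H-1,3-dioxin-4-one F13 as a mixture at the new carbinol.
- Dess–Martin periodinane with NaHCO3 in CH2Cl2 oxidises F13 to 13.

**Step 6.** Allyl transposition in the transmetallation may attach the branched 1,1-dimethylallyl isomer, and oxidative addition at the bromide next to the methoxy group may be slow.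

The fallback separates carbon–carbon coupling from the trisubstituted olefin. It sets out from 8 and returns at 9.
- Stille coupling with allyltributylstannane and Pd(PPh3)4, which has no regiochemical choice, gives (S)-3-{3-allyl-5-[(E)-3-hydroxy-3-methylbut-1-enyl]-4-methoxyphenyl}-3-hydroxy-N-methoxy-N-methylpropanamide F14.
- Cross metathesis with 2-methylbut-2-ene and the second-generation Grubbs catalyst converts the allyl into the prenyl group of 9; the hindered styrene next to the quaternary carbinol should react much more slowly.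

## Further compounds

F1 | step 12 | 3-{3-[(E)-3-hydroxy-3-methylbut-1-enyl]-4-methoxy-5-(3-methylbut-2-enyl)phenyl}-N-methoxy-N-methyl-3-oxopropanamide | CON(C)C(=O)CC(=O)c1cc(CC=C(C)C)c(OC)c(/C=C/C(C)(C)O)c1
F2 | step 12 | (R)-3-hydroxy-3-{3-[(E)-3-hydroxy-3-methylbut-1-enyl]-4-methoxy-5-(3-methylbut-2-enyl)phenyl}-N-methoxy-N-methylpropanamide | CON(C)C(=O)C[C@@H](O)c1cc(CC=C(C)C)c(OC)c(/C=C/C(C)(C)O)c1
F3 | step 12 | (R)-N-methoxy-3-{4-methoxy-3-(3-methylbut-2-enyl)-5-[(E)-3-methyl-3-(triethylsilyloxy)but-1-enyl]phenyl}-N-methyl-3-(triethylsilyloxy)propanamide | CON(C)C(=O)C[C@@H](O[Si](CC)(CC)CC)c1cc(CC=C(C)C)c(OC)c(/C=C/C(C)(C)O[Si](CC)(CC)CC)c1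
F4 | step 12 | 2,2-dimethyl-6-[(6R)-6-{4-methoxy-3-(3-methylbut-2-enyl)-5-[(E)-3-methyl-3-(triethylsilyloxy)but-1-enyl]phenyl}-2,4-dioxo-6-(triethylsilyloxy)hexyl]-4H-1,3-dioxin-4-one | CC1(C)OC(=O)C=C(CC(=O)CC(=O)C[C@@H](O[Si](CC)(CC)CC)c2cc(CC=C(C)C)c(OC)c(/C=C/C(C)(C)O[Si](CC)(CC)CC)c2)O1
F5 | step 12 | methyl (9R)-9-{4-methoxy-3-(3-methylbut-2-enyl)-5-[(E)-3-methyl-3-(triethylsilyloxy)but-1-enyl]phenyl}-3,5,7-trioxo-9-(triethylsilyloxy)nonanoate | COC(=O)CC(=O)CC(=O)CC(=O)C[C@@H](O[Si](CC)(CC)CC)c1cc(CC=C(C)C)c(OC)c(/C=C/C(C)(C)O[Si](CC)(CC)CC)c1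
F6 | step 12 | (R)-3-{4-methoxy-3-(3-methylbut-2-enyl)-5-[(E)-3-methyl-3-(triethylsilyloxy)but-1-enyl]phenyl}-3-(triethylsilyloxy)-1-(2,4,6-trihydroxyphenyl)propan-1-one | O=C(C[C@@H](O[Si](CC)(CC)CC)c1cc(CC=C(C)C)c(OC)c(/C=C/C(C)(C)O[Si](CC)(CC)CC)c1)c1c(O)cc(O)cc1O
F7 | step 12 | (R)-3-hydroxy-3-{3-[(E)-3-hydroxy-3-methylbut-1-enyl]-4-methoxy-5-(3-methylbut-2-enyl)phenyl}-1-(2,4,6-trihydroxyphenyl)propan-1-one | O=C(C[C@@H](O)c1cc(CC=C(C)C)c(OC)c(/C=C/C(C)(C)O)c1)c1c(O)cc(O)cc1O
F8 | step 10 | allyl (7S)-7-{4-methoxy-3-(3-methylbut-2-enyl)-5-[(E)-3-methyl-3-(triethylsilyloxy)but-1-enyl]phenyl}-3,5-dioxo-7-(triethylsilyloxy)heptanoate | C=CCOC(=O)CC(=O)CC(=O)C[C@H](O[Si](CC)(CC)CC)c1cc(CC=C(C)C)c(OC)c(/C=C/C(C)(C)O[Si](CC)(CC)CC)c1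
F9 | step 10 | allyl 2-[(2S)-2-{3-[(E)-3-hydroxy-3-methylbut-1-enyl]-4-methoxy-5-(3-methylbut-2-enyl)phenyl}-4-oxo-3,4-dihydro-2H-pyran-6-yl]acetate | C=CCOC(=O)CC1=CC(=O)C[C@@H](c2cc(CC=C(C)C)c(OC)c(/C=C/C(C)(C)O)c2)O1
F10 | step 10 | 2-[(2S)-2-{3-[(E)-3-hydroxy-3-methylbut-1-enyl]-4-methoxy-5-(3-methylbut-2-enyl)phenyl}-4-oxo-3,4-dihydro-2H-pyran-6-yl]acetic acid | OC(=O)CC1=CC(=O)C[C@@H](c2cc(CC=C(C)C)c(OC)c(/C=C/C(C)(C)O)c2)O1
F11 | step 10 | (2S)-2-{3-[(E)-3-hydroxy-3-methylbut-1-enyl]-4-methoxy-5-(3-methylbut-2-enyl)phenyl}-6-[2-(imidazol-1-yl)-2-oxoethyl]-2,3-dihydro-4H-pyran-4-one | O=C(CC1=CC(=O)C[C@@H](c2cc(CC=C(C)C)c(OC)c(/C=C/C(C)(C)O)c2)O1)n1ccnc1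
F12 | step 9 | (S)-3-{4-methoxy-3-(3-methylbut-2-enyl)-5-[(E)-3-methyl-3-(triethylsilyloxy)but-1-enyl]phenyl}-3-(triethylsilyloxy)propanal | O=CC[C@H](O[Si](CC)(CC)CC)c1cc(CC=C(C)C)c(OC)c(/C=C/C(C)(C)O[Si](CC)(CC)CC)c1
F13 | step 9 | 6-[(6S)-4-hydroxy-6-{4-methoxy-3-(3-methylbut-2-enyl)-5-[(E)-3-methyl-3-(triethylsilyloxy)but-1-enyl]phenyl}-2-oxo-6-(triethylsilyloxy)hexyl]-2,2-dimethyl-4H-1,3-dioxin-4-one | CC1(C)OC(=O)C=C(CC(=O)CC(O)C[C@H](O[Si](CC)(CC)CC)c2cc(CC=C(C)C)c(OC)c(/C=C/C(C)(C)O[Si](CC)(CC)CC)c2)O1
F14 | step 6 | (S)-3-{3-allyl-5-[(E)-3-hydroxy-3-methylbut-1-enyl]-4-methoxyphenyl}-3-hydroxy-N-methoxy-N-methylpropanamide | CON(C)C(=O)C[C@H](O)c1cc(CC=C)c(OC)c(/C=C/C(C)(C)O)c1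
A1 | alternative 1 | (S)-4-(tert-butyldimethylsilyloxy)-2-{3-[(E)-3-(tert-butyldimethylsilyloxy)-3-methylbut-1-enyl]-4-methoxy-5-(3-methylbut-2-enyl)phenyl}-5,7-bis(triisopropylsilyloxy)-2H-chromene | CC(C)(C)[Si](C)(C)OC1=C[C@@H](c2cc(CC=C(C)C)c(OC)c(/C=C/C(C)(C)O[Si](C)(C)C(C)(C)C)c2)Oc2cc(O[Si](C(C)C)(C(C)C)C(C)C)cc(O[Si](C(C)C)(C(C)C)C(C)C)c12
A2 | alternative 1 | tert-butyl{1-[2-({(1S)-1-[3-((E)-3-(tert-butyldimethylsilyloxy)-3-methylbut-1-enyl)-4-methoxy-5-(3-methylbut-2-enyl)phenyl]prop-2-enyl}oxy)-4,6-bis(triisopropylsilyloxy)phenyl]vinyloxy}dimethylsilane | C=C[C@@H](c1cc(CC=C(C)C)c(OC)c(/C=C/C(C)(C)O[Si](C)(C)C(C)(C)C)c1)Oc1cc(O[Si](C(C)C)(C(C)C)C(C)C)cc(O[Si](C(C)C)(C(C)C)C(C)C)c1C(=C)O[Si](C)(C)C(C)(C)C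
A3 | alternative 2 | (S)-2-[3-iodo-4-methoxy-5-(3-methylbut-2-enyl)phenyl]-5,7-bis(triisopropylsilyloxy)chroman-4-one | O=C1C[C@@H](c2cc(CC=C(C)C)c(OC)c(I)c2)Oc2cc(O[Si](C(C)C)(C(C)C)C(C)C)cc(O[Si](C(C)C)(C(C)C)C(C)C)c12
A4 | alternative 2 | (S)-3-[3,5-bis(triisopropylsilyloxy)phenoxy]-3-[3-iodo-4-methoxy-5-(3-methylbut-2-enyl)phenyl]propanoic acid | OC(=O)C[C@@H](c1cc(CC=C(C)C)c(OC)c(I)c1)Oc1cc(O[Si](C(C)C)(C(C)C)C(C)C)cc(O[Si](C(C)C)(C(C)C)C(C)C)c1
A5 | alternative 3 | (S)-2-{4-methoxy-3-(3-methylbut-2-enyl)-5-[(E)-3-methyl-3-(triethylsilyloxy)but-1-enyl]phenyl}-5,7-bis(triisopropylsilyloxy)chroman-4-one | O=C1C[C@@H](c2cc(CC=C(C)C)c(OC)c(/C=C/C(C)(C)O[Si](CC)(CC)CC)c2)Oc2cc(O[Si](C(C)C)(C(C)C)C(C)C)cc(O[Si](C(C)C)(C(C)C)C(C)C)c12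
A6 | alternative 3 | 2-diazo-1-[2-({4-methoxy-3-(3-methylbut-2-enyl)-5-[(E)-3-methyl-3-(triethylsilyloxy)but-1-enyl]phenyl}methoxy)-4,6-bis(triisopropylsilyloxy)phenyl]ethanone | [N-]=[N+]=CC(=O)c1c(OCc2cc(CC=C(C)C)c(OC)c(/C=C/C(C)(C)O[Si](CC)(CC)CC)c2)cc(O[Si](C(C)C)(C(C)C)C(C)C)cc1O[Si](C(C)C)(C(C)C)C(C)C
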